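The autumn run is the neighbour of amber: it has the same charge in the same kind of closed, stirred flask, but its last reading is at 30.0 h, and amber is opened at 50 h.

| flask | substrate | partner | remark | time |
|---|---|---|---|---|
| autumn | 0.073 M | 1.3 equiv | run made earlier |  |
| winter | 0.073 M | 0.65 equiv | run made earlier |  |
| midnight | 0.073 M | 2.6 equiv | run made earlier |  |
| spring | 0.15 M | 1.3 equiv | run made earlier |  |
| grey | 0.073 M | 1.30 equiv (fed, over 50.0 h) | a stirred flask in which partner is dosed at a steady rate over 50.0 h without added volume, worked up at 50 h | 50 h |
| teal | 0.073 M (fed, over 50.0 h) | 1.30 equiv | a stirred flask in which substrate is dosed at a steady rate over 50.0 h without added volume, worked up at 50 h | 50 h |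
| red | 0.073 M | 1.30 equiv | a single well-mixed tank run continuously and read at steady state, 50 h in it on average |  |
| amber | 0.073 M | 1.30 equiv | a closed flask charged with all of it at once and left for 50 h | 50 h |

| autumn: time / h | autumn: target / % | winter: time / h | winter: target / % | midnight: time / h | midnight: target / % | spring: time / h | spring: target / % |
|---|---|---|---|---|---|---|---|
| 4.00 | 5.4 | 4.00 | 2.9 | 8.00 | 35.3 | 2.50 | 2.8 |
| 10.0 | 27.1 | 10.0 | 14.6 | 15.0 | 68.4 | 6.00 | 20.5 |
| 20.0 | 54.1 | 20.0 | 30.8 | 25.0 | 79.5 | 12.0 | 50.5 |
| 30.0 | 64.2 | 30.0 | 39.7 | 30.0 | 79.4 | 30.0 | 73.0 |

(standard deviation of a reading: 0.5 percentage points)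

1. the set-up with the highest amount of target at the outlet or at the end, in percent of the substrate put in ("none" if the first two lie within 2 percentage points) (grey / teal / red / amber / none)
2. amount of target at the outlet or at the end, in percent of the substrate put in, grey
3. amount of target at the outlet or at the end, in percent of the substrate put in, teal
4. amount of target at the outlet or at the end, in percent of the substrate put in, red
5. amount of target at the outlet or at the end, in percent of the substrate put in, amber

- the stated concentrations are those of everything mixed, before any reaction; amounts are the same in each set-up
- the numbers in the tables scatter with a standard deviation of 0.5 percentage points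
- the feed brings no volume worth counting
- the earlier runs were made in a closed, stirred flask

The midnight run shows what the later hours can do. With more partner, it stays flat from 79.5% at 25.0 h to 79.4% at 30.0 h. I read that flat top as a balance, with target being lost slowly, rather than as a fixed ceiling. A first-order loss is a straight line in logarithms, so all you need is the age of the target. Midnight passes 50% of its charge between 8.00 h and 15.0 h, so at the top its target is on average 16.0 h old. Taking the shortfall from 100% as loss gives the loss time, the time constant in which standing target falls by a factor e: 69.6 h, a reading.

Autumn passes 50% shortly before 20.0 h, so in amber the target is about 30.0 h old at the end. That is older than at midnight's top, so by my reckoning amber keeps 65.0% of what was made and ends near autumn's last reading, 64.2%. In the red tank, ages spread around a mean of 50 h, and the share kept is 58.2%, lower than in amber. With the forecast's conversion of about 70%, I get 40.7% for red.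

The forecast differs from this. It says amber is best, with grey 52%, teal 50%, red 52% and amber 72%, on the grounds “so I assume about 80% selectivity regardless of conditions”.

    partner → second intermediate (k = 0.00200 min⁻¹)
    open intermediate + second intermediate → target (k = 0.0220 L mol⁻¹ min⁻¹)
    target → over-reaction product (k = 1.80 × 10⁻⁴ min⁻¹)
    substrate → open intermediate (k = 0.00550 min⁻¹)

The flask gives amber as best at 63.6%, with grey 52.5%, teal 54.7% and red 42.3%, so amber lies 8.4 percentage points and red 9.7 points below the forecast. Target's half-life against over-reaction product, 64 h, is longer than the 2.1 h of substrate and the 5.8 h of partner, yet it is of the same order as the 50 h these flasks last. The 50 h that the contents of the red tank spend in it on average is 0.718 of the loss time of 69.6 h read from midnight, and the red tank gives 42.3%, with partner standing at 0.0136 M in it.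

The earlier runs and the new flask are simulated for an exercise.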